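**Retrosynthetic overview**
1. Methyl 3,5-dioxohexanoate (1) and methyl (2R,3S)-3-phenylglycidate (2) are the fragments of the open-chain epoxy triketo ester 3 (C6–C7 disconnection, polyanion Claisen acylation).
2. Key disconnection: both rings of the chromanone are cut back to chain 3; ring A comes from a polyketide-type Claisen aromatisation giving epoxy ketone 4 (not isolated), and ring C from 6-endo opening of its oxirane, giving pinobanksin 5.
3. Last disconnection is the C3–O acyl bond: 5 and (R)-2-methylbutanoic acid (6) give the 3,7-diester 7 (not isolated), whose aryl ester is cleaved in the same pot to target 8.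
4. Ring order: the phenyl ring and the oxirane are bought; ring A forms first and ring C second, in one flask.
5. Stereochemistry: C3 is the glycidate C2 (untouched), C2 is the glycidate C3 after one inversion, and the acyl stereocentre comes from 6.

Assumption: 1, 2 and 6 are bought as catalogue chemicals in the configurations shown (2 and 6 at ≥98% ee).

**Route**

Step 1
Reactants: 1 methyl 3,5-dioxohexanoate; 2 methyl (2R,3S)-3-phenyloxirane-2-carboxylate
Product: 3 methyl 3,5,7-trioxo-7-[(2R,3S)-3-phenyloxiran-2-yl]heptanoate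
Conditions: 1 (2.2 equiv), LiN(i-Pr)2 (LDA, 6.6 equiv), THF, −78 → 0 °C; then 2 (1.0 equiv), −78 → −40 °C; AcOH quench at −78 °C
Reagents that add atoms: none
Why: Harris-type polyanion acylation (crossed Claisen condensation): the terminal C6 carbanion of the trianion of 1 is its most nucleophilic site and adds to the ester carbonyl of 2 faster than to the oxirane, the second equivalent of trianion deprotonates the new 1,3-diketone so nothing over-adds, and neither oxirane stereocentre is touched.

Step 2
Reactants: 3 methyl 3,5,7-trioxo-7-[(2R,3S)-3-phenyloxiran-2-yl]heptanoate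
Product: 5 (2R,3R)-3,5,7-trihydroxy-2-phenyl-2,3-dihydro-4H-chromen-4-one (pinobanksin), via oxiranyl trihydroxyphenyl ketone 4 (not isolated)
Conditions: KOH (2 M, degassed H2O/MeOH 4:1), Ar, 0 °C → rt; then conc. HCl to pH 1, 45 °C (same flask)
Reagents that add atoms: none
Why: Proposed new method: in the polyanion made by KOH all three ketones are enolised and only the ester carbonyl stays electrophilic, so C6 attacks C1 (Claisen/Dieckmann-type cyclisation, loss of methoxide, aromatisation) to build ring A as ketone 4, whose trans-oxirane tolerates alkali because its α-hydrogen cannot enolise; on acidification an ortho-hydroxyl opens the protonated oxirane at the benzylic carbon in a 6-endo, invertive fashion, which closes ring C and gives the 2,3-trans (2R,3R) product with C3 retained from the glycidate; the closest known reactions are the KOH-induced Claisen cyclisation of 3,5,7-trioxo esters to acylphloroglucinols (biomimetic polyketide aromatisation) and the HCl/MeOH cyclisation of 2'-hydroxychalcone epoxides to trans-dihydroflavonols.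

Step 3
Reactants: 5 (2R,3R)-3,5,7-trihydroxy-2-phenyl-2,3-dihydro-4H-chromen-4-one; 6 (2R)-2-methylbutanoic acid
Product: 8 (2R,3R)-5,7-dihydroxy-4-oxo-2-phenyl-3,4-dihydro-2H-chromen-3-yl (2R)-2-methylbutanoate, via 3,7-diester 7 (not isolated)
Conditions: 6 (2.6 equiv), N,N'-diisopropylcarbodiimide (DIC, 2.6 equiv), DMAP (0.2 equiv), CH2Cl2, 0 °C → rt; then MeOH, NH4OAc (1 equiv, unchanged), rt
Reagents that add atoms: none
Why: Steglich esterification acylates the 3-OH and the acidic 7-OH while the chelated 5-OH stays free, and the 7-O-aryl ester (an activated ester of a vinylogous acid) is then methanolysed selectively (chemoselective aryl-ester cleavage) while the hindered alkyl ester at C3 stays; no stereocentre is touched, and the acyl stereocentre is brought in by 6 without a ketene-forming base.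

**Compound list**
1 | methyl 3,5-dioxohexanoate | COC(=O)CC(=O)CC(C)=O | starting material
2 | methyl (2R,3S)-3-phenyloxirane-2-carboxylate | COC(=O)[C@@H]1O[C@H]1c1ccccc1 | starting material
3 | methyl 3,5,7-trioxo-7-[(2R,3S)-3-phenyloxiran-2-yl]heptanoate | COC(=O)CC(=O)CC(=O)CC(=O)[C@@H]1O[C@H]1c1ccccc1 | intermediate
4 | [(2R,3S)-3-phenyloxiran-2-yl](2,4,6-trihydroxyphenyl)methanone | O=C(c1c(O)cc(O)cc1O)[C@@H]1O[C@H]1c1ccccc1 | intermediate
5 | (2R,3R)-3,5,7-trihydroxy-2-phenyl-2,3-dihydro-4H-chromen-4-one (pinobanksin) | O[C@H]1C(=O)c2c(O)cc(O)cc2O[C@@H]1c1ccccc1 | intermediate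
6 | (2R)-2-methylbutanoic acid | CC[C@@H](C)C(=O)O | starting material
7 | (2R,3R)-5-hydroxy-4-oxo-2-phenyl-3,4-dihydro-2H-chromene-3,7-diyl bis[(2R)-2-methylbutanoate] | CC[C@@H](C)C(=O)O[C@H]1C(=O)c2c(O)cc(OC(=O)[C@H](C)CC)cc2O[C@@H]1c1ccccc1 | intermediate
8 | (2R,3R)-5,7-dihydroxy-4-oxo-2-phenyl-3,4-dihydro-2H-chromen-3-yl (2R)-2-methylbutanoate | CC[C@@H](C)C(=O)O[C@H]1C(=O)c2c(O)cc(O)cc2O[C@@H]1c1ccccc1 | target

**Step count**
Total steps: 3. Longest linear sequence: 3 (steps 1, 2, 3).

**Steps most likely to fail, with fallbacks**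

Step 2 (highest risk). The chain may cyclise in the aldol sense to a resorcylate instead of the Claisen sense. The oxirane may also be opened by hydroxide or methoxide, or at the α-carbon to give a benzofuranone. The fallback keeps the open-chain polyketide logic but carries the two carbinol carbons as a base-stable acetonide and closes ring C in a separate step. It sets out from 1. The trianion of 1 (LiN(i-Pr)2, THF, as in step 1) is acylated with methyl (4R,5S)-2,2-dimethyl-5-phenyl-1,3-dioxolane-4-carboxylate F1, itself made from purchased methyl (2R,3S)-2,3-dihydroxy-3-phenylpropanoate with 2,2-dimethoxypropane and catalytic TsOH. This gives methyl 7-[(4R,5S)-2,2-dimethyl-5-phenyl-1,3-dioxolan-4-yl]-3,5,7-trioxoheptanoate F2. Aqueous KOH then closes ring A alone to [(4R,5S)-2,2-dimethyl-5-phenyl-1,3-dioxolan-4-yl](2,4,6-trihydroxyphenyl)methanone F3. Aqueous CF3CO2H removes the acetonide to give (2R,3S)-2,3-dihydroxy-3-phenyl-1-(2,4,6-trihydroxyphenyl)propan-1-one F4. PPh3 and diisopropyl azodicarboxylate in THF at 0 °C close ring C by intramolecular Mitsunobu etherification with inversion at the benzylic carbon. The fallback comes back to the route at 5 and also bypasses step 1.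

Step 1. The strongly basic trianion may deprotonate or open the glycidate, and proton transfer from the product consumes a second equivalent of trianion. The fallback changes the acyl donor to one that releases the ketone only on work-up. It sets out from 2, which is converted with MeNHOMe·HCl and LiN(SiMe3)2 in THF at −20 °C into (2R,3S)-N-methoxy-N-methyl-3-phenyloxirane-2-carboxamide F5. F5 is added at −78 °C to only 1.2 equivalents of the trianion of 1. The chelated tetrahedral adduct survives until the AcOH quench, so the product never meets excess carbanion. The fallback comes back to the route at 3.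

Step 3. Incomplete acylation of the hindered 3-OH or partial loss of the 3-ester during aryl-ester cleavage would lower the yield. The fallback replaces over-acylation and selective cleavage by protection of the 7-OH. It sets out from 5, which with TBSCl (1.05 equiv) and imidazole in DMF at 0 °C gives (2R,3R)-7-[(tert-butyldimethylsilyl)oxy]-3,5-dihydroxy-2-phenyl-2,3-dihydro-4H-chromen-4-one F6. Esterification with 6 (1.3 equiv), DIC and DMAP in CH2Cl2 gives (2R,3R)-7-[(tert-butyldimethylsilyl)oxy]-5-hydroxy-4-oxo-2-phenyl-3,4-dihydro-2H-chromen-3-yl (2R)-2-methylbutanoate F7. HF·pyridine in THF at 0 °C removes the silyl group, and the fallback comes back to the route at 8.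

**Further compounds**
F1 | step 2 | methyl (4R,5S)-2,2-dimethyl-5-phenyl-1,3-dioxolane-4-carboxylate | COC(=O)[C@@H]1OC(C)(C)O[C@H]1c1ccccc1
F2 | step 2 | methyl 7-[(4R,5S)-2,2-dimethyl-5-phenyl-1,3-dioxolan-4-yl]-3,5,7-trioxoheptanoate | COC(=O)CC(=O)CC(=O)CC(=O)[C@@H]1OC(C)(C)O[C@H]1c1ccccc1
F3 | step 2 | [(4R,5S)-2,2-dimethyl-5-phenyl-1,3-dioxolan-4-yl](2,4,6-trihydroxyphenyl)methanone | O=C(c1c(O)cc(O)cc1O)[C@@H]1OC(C)(C)O[C@H]1c1ccccc1
F4 | step 2 | (2R,3S)-2,3-dihydroxy-3-phenyl-1-(2,4,6-trihydroxyphenyl)propan-1-one | O=C(c1c(O)cc(O)cc1O)[C@H](O)[C@@H](O)c1ccccc1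
F5 | step 1 | (2R,3S)-N-methoxy-N-methyl-3-phenyloxirane-2-carboxamide | CON(C)C(=O)[C@@H]1O[C@H]1c1ccccc1
F6 | step 3 | (2R,3R)-7-[(tert-butyldimethylsilyl)oxy]-3,5-dihydroxy-2-phenyl-2,3-dihydro-4H-chromen-4-one | O[C@H]1C(=O)c2c(O)cc(O[Si](C)(C)C(C)(C)C)cc2O[C@@H]1c1ccccc1
F7 | step 3 | (2R,3R)-7-[(tert-butyldimethylsilyl)oxy]-5-hydroxy-4-oxo-2-phenyl-3,4-dihydro-2H-chromen-3-yl (2R)-2-methylbutanoate | CC[C@@H](C)C(=O)O[C@H]1C(=O)c2c(O)cc(O[Si](C)(C)C(C)(C)C)cc2O[C@@H]1c1ccccc1
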